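Labdane numbering: ring A = C1–C5/C10, ring B = C5–C10. Ring B is a cyclohexene whose C7=C8 bond lies opposite the C5–C10 fusion bond, so it is cut by a Diels–Alder reaction into a C6–C9 diene that already carries the side chain and a C5=C10 dienophile. Since the C10 methyl (C20) and C4 are cis on ring B, the dienophile is an (S)-butenolide that ties C20 (lactone carbonyl) to O–C4. One endo cycloaddition, anti to the γ-chain, forms C5–C6 and C9–C10 and sets C5, C9 and C10. Ring A then closes by enolate alkylation; the lactone becomes the C20 methyl and a C4 ketone, from which C4, C19 and the 2α-alcohol are built.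

Key step: step 7

Remark on the chemistry: α and β refer to the usual labdane drawing with the C10 methyl (C20) β.
Remark on the chemistry: the (R,R)-ProPhenol ligand is assumed to deliver the S carbinol in step 5; if the sense is opposite, its enantiomer is used.

Step 1
Reactants: 1 geraniol
Product: 2 geranyl 4-methoxybenzyl ether
Conditions: NaH, PMBCl, n-Bu4NI (cat.), THF/DMF, 0 → 23 °C
Reagents that add atoms: 4-methoxybenzyl chloride, COc1ccc(CCl)cc1
Why: Williamson etherification of the primary allylic alkoxide installs a protecting group that should survive heat, strong base and hydride and is removed oxidatively at the end.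

Step 2
Reactants: 2 geranyl 4-methoxybenzyl ether
Product: 4 (2E,6E)-8-[(4-methoxybenzyl)oxy]-2,6-dimethylocta-2,6-dienal, via allylic alcohol 3 (not isolated)
Conditions: SeO2 (cat.), t-BuOOH, salicylic acid (cat.), CH2Cl2, 23 °C; then MnO2, CH2Cl2, 23 °C
Reagents that add atoms: tert-butyl hydroperoxide, CC(C)(C)OO (oxygen source, relayed by SeO2, O=[Se]=O)
Why: Riley allylic oxidation should select the E-methyl group of the electron-rich terminal alkene with retention of the E geometry, and MnO2 then oxidises only the allylic alcohol.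

Step 3
Reactants: 4 (2E,6E)-8-[(4-methoxybenzyl)oxy]-2,6-dimethylocta-2,6-dienal
Product: 5 1-methoxy-4-({[(2E,6E)-3,7-dimethylnona-2,6,8-trien-1-yl]oxy}methyl)benzene (the diene)
Conditions: Ph3PCH3Br, KOt-Bu, THF, 0 °C
Reagents that add atoms: methyltriphenylphosphonium bromide, C[P+](c1ccccc1)(c1ccccc1)c1ccccc1.[Br-]
Why: Wittig methylenation of the enal proceeds by 1,2-addition and leaves the E-trisubstituted alkene untouched, giving the (E)-1,3-diene with the side chain on the outside.

Step 4
Reactants: 6 4-chlorobutan-1-ol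
Product: 7 4-chlorobutanal
Conditions: TEMPO (cat.), PhI(OAc)2, CH2Cl2, 23 °C
Reagents that add atoms: none
Why: Oxoammonium-mediated alcohol oxidation should stop at the aldehyde and tolerate the primary chloride.

Step 5
Reactants: 7 4-chlorobutanal; 8 methyl propiolate
Product: 10 methyl (S)-7-chloro-4-hydroxyhept-2-ynoate, via zinc alkynylide 9 (not isolated)
Conditions: 8, Me2Zn, (R,R)-ProPhenol (cat.), Ph3PO (cat.), toluene, 0 °C; then 7, 4 °C
Reagents that add atoms: none
Why: Catalytic enantioselective alkynylation (addition of the zinc acetylide inside the dinuclear zinc–ProPhenol pocket) sets the S carbinol centre that becomes C4 and later steers the cycloaddition.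

Step 6
Reactants: 10 methyl (S)-7-chloro-4-hydroxyhept-2-ynoate
Product: 12 (S)-5-(3-chloropropyl)furan-2(5H)-one, via Z-hydroxy enoate 11 (not isolated)
Conditions: H2 (1 atm), Pd/CaCO3 poisoned with Pb(OAc)2, quinoline, EtOAc, 23 °C; then PPTS (cat.), CH2Cl2, 23 °C
Reagents that add atoms: none
Why: Cis-semihydrogenation of the alkyne places the ester next to the hydroxyl, so lactonisation gives the butenolide without touching the stereocentre or the alkyl chloride.

Step 7
Reactants: 12 (S)-5-(3-chloropropyl)furan-2(5H)-one; 5 the diene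
Product: 13 cis-fused cycloadduct, 3-(3-chloropropyl)-6-methyl-7-{(3E)-5-[(4-methoxybenzyl)oxy]-3-methylpent-3-en-1-yl}-3a,4,7,7a-tetrahydroisobenzofuran-1(3H)-one (H5 and H10 cis; side chain at C9 cis to the lactone; chloropropyl chain on the face of H5 and H10)
Conditions: toluene, BHT (cat.), 150 °C, sealed tube
Reagents that add atoms: none
Why: The electron-poor butenolide C5=C10 bond and the s-cis C6=C7–C8=C9 diene react in a concerted, asynchronous thermal [4+2] Diels–Alder reaction, the closest known type being cycloadditions of 5-substituted furan-2(5H)-ones with acyclic dienes. Ring B is closed in the intermolecular suprafacial/suprafacial mode, and the lactone ring is carried along cis-fused. C5 and C10 arise from cis addition to the ring-locked Z alkene, which puts H5 and H10 on one face and the lactone carbonyl C20 and O–C4 on the other, the arrangement that becomes the trans A/B fusion once C1 replaces H10. C9 is set by the endo transition state of the (E)-diene, which places the side chain cis to the lactone and hence cis to C20. The absolute sense comes from the S centre C4, because the diene adds to the face opposite the 3-chloropropyl chain. The step needs "ortho" regiochemistry (C6 to the β-carbon C5, C9 to the α-carbon C10), which the larger HOMO coefficient at the unsubstituted terminus of the 1-alkyl diene and the larger LUMO coefficient at the lactone β-carbon should secure.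

Step 8
Reactants: 13 cis-fused cycloadduct
Product: 15 15-[(4-methoxybenzyl)oxy]-18,19-dinorlabda-7,13E-dien-20,4β-olide, via potassium enolate 14 (not isolated)
Conditions: KN(SiMe3)2, n-Bu4NI (cat.), THF, −78 → 23 °C
Reagents that add atoms: none
Why: Intramolecular 6-exo-tet alkylation of the lactone enolate closes ring A; the chain sits on the convex face where H10 was, so C1 can bond to C10 only there, which makes C10 quaternary with C20 β and the A/B fusion trans.

Step 9
Reactants: 15 the 20,4β-olide
Product: 16 15-[(4-methoxybenzyl)oxy]-4β,20-epoxy-18,19-dinorlabda-7,13E-dien-20-ol (lactol, both C20 epimers)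
Conditions: i-Bu2AlH, CH2Cl2, −78 °C
Reagents that add atoms: none
Why: Partial hydride reduction of the lactone stops at the tetrahedral aluminium hemiacetal, which gives the bridged lactol (C20 at the aldehyde level) on work-up.

Step 10
Reactants: 16 the lactol
Product: 18 15-[(4-methoxybenzyl)oxy]-18,19-dinorlabda-7,13E-dien-4β-ol, via hydrazone 17 (not isolated)
Conditions: N2H4·H2O, KOH, diethylene glycol, 130 → 200 °C
Reagents that add atoms: none
Why: Wolff–Kishner reduction (Huang–Minlon variant) of the ring-opened hydroxy-aldehyde tautomer turns C20 into the angular methyl and frees the 4β-hydroxyl without touching a stereocentre.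

Step 11
Reactants: 18 the 4β-alcohol
Product: 19 15-[(4-methoxybenzyl)oxy]-18,19-dinorlabda-7,13E-dien-4-one
Conditions: DMP, NaHCO3, CH2Cl2, 23 °C
Reagents that add atoms: none
Why: Buffered hypervalent-iodine oxidation gives the C4 ketone without base, so the trans C5–H, now α to the carbonyl, should not epimerise.

Step 12
Reactants: 19 the C4 ketone
Product: 21 15-[(4-methoxybenzyl)oxy]-18,19-dinorlabda-3,7,13E-trien-4-yl trifluoromethanesulfonate, via potassium enolate 20 (not isolated)
Conditions: KN(SiMe3)2, THF, −78 °C (ketone added to base); then PhNTf2, −78 → 0 °C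
Reagents that add atoms: N-phenylbis(trifluoromethanesulfonimide), O=S(=O)(N(c1ccccc1)S(=O)(=O)C(F)(F)F)C(F)(F)F
Why: Kinetic deprotonation takes a C3 methylene proton and not the hindered ring-fusion C5–H, and O-sulfonylation fixes the C3=C4 enol triflate with C5 untouched.

Step 13
Reactants: 21 the enol triflate
Product: 22 methyl 15-[(4-methoxybenzyl)oxy]-18-norlabda-3,7,13E-trien-19-oate
Conditions: Pd(OAc)2 (cat.), dppp (cat.), CO (1 atm), MeOH, Et3N, DMF, 60 °C
Reagents that add atoms: carbon monoxide, [C-]#[O+]; methanol, CO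
Why: Palladium-catalysed methoxycarbonylation of the alkenyl triflate (oxidative addition, CO insertion, methanolysis) attaches C19 to C4 as an ester.

Step 14
Reactants: 22 the conjugated ester
Product: 24 methyl 15-[(4-methoxybenzyl)oxy]labda-2,7,13E-trien-19-oate, via lithium dienolate 23 (not isolated)
Conditions: LiN(i-Pr)2, HMPA, THF, −78 °C; then MeI, −78 → −40 °C
Reagents that add atoms: iodomethane, CI
Why: Deconjugative alkylation: γ-deprotonation at C2 gives the extended enolate, which reacts at the α-carbon C4, and MeI should approach the α-face opposite the axial C10 methyl, so the new methyl is 4α, the ester 4β, and the alkene moves to C2=C3.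

Step 15
Reactants: 24 the quaternary ester
Product: 25 15-[(4-methoxybenzyl)oxy]labda-2,7,13E-trien-19-ol
Conditions: LiAlH4, THF, 0 → 23 °C
Reagents that add atoms: none
Why: Hydride reduction of the hindered ester gives the neopentyl C19 alcohol, while the isolated alkenes and the benzyl-type ether are inert.

Step 16
Reactants: 25 the C19 alcohol
Product: 26 19-acetoxy-15-[(4-methoxybenzyl)oxy]labda-2,7,13E-triene
Conditions: Ac2O, pyridine, DMAP (cat.), CH2Cl2, 23 °C
Reagents that add atoms: acetic anhydride, CC(=O)OC(C)=O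
Why: Nucleophile-catalysed acylation of the only free hydroxyl installs the 19-acetate.

Step 17
Reactants: 26 the 19-acetate
Product: 28 19-acetoxy-15-[(4-methoxybenzyl)oxy]labda-7,13E-dien-2α-ol, via organoborane 27 (not isolated)
Conditions: Sia2BH (from BH3·THF and 2-methylbut-2-ene), THF, 0 → 23 °C; then 30% H2O2, aq. NaOAc, 0 °C
Reagents that add atoms: hydrogen peroxide, OO
Why: Hydroboration–oxidation with a bulky dialkylborane should take only the cis-disubstituted C2=C3 alkene, place boron on C2 (remote from quaternary C4) from the α-face opposite the axial C19 and C20 groups, and give the equatorial 2α-alcohol with retention on oxidation.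

Step 18
Reactants: 28 the 15-O-(4-methoxybenzyl) ether of the target
Product: 29 19-acetoxylabda-7,13E-diene-2α,15-diol (target)
Conditions: DDQ, CH2Cl2/pH 7 buffer, 0 °C
Reagents that add atoms: none
Why: Oxidative cleavage of the 4-methoxybenzyl ether (benzylic hydride abstraction, then hydrolysis of the hemiacetal) frees the C15 allylic alcohol and should leave the acetate, the secondary alcohol and the alkenes untouched.

Compound list
1 | geraniol | CC(C)=CCC/C(C)=C/CO | starting material
2 | geranyl 4-methoxybenzyl ether | CC(C)=CCC/C(C)=C/COCc1ccc(OC)cc1 | intermediate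
3 | (2E,6E)-8-[(4-methoxybenzyl)oxy]-2,6-dimethylocta-2,6-dien-1-ol (not isolated) | OC/C(C)=C/CC/C(C)=C/COCc1ccc(OC)cc1 | intermediate
4 | (2E,6E)-8-[(4-methoxybenzyl)oxy]-2,6-dimethylocta-2,6-dienal | O=C/C(C)=C/CC/C(C)=C/COCc1ccc(OC)cc1 | intermediate
5 | 1-methoxy-4-({[(2E,6E)-3,7-dimethylnona-2,6,8-trien-1-yl]oxy}methyl)benzene | C=C/C(C)=C/CC/C(C)=C/COCc1ccc(OC)cc1 | intermediate
6 | 4-chlorobutan-1-ol | OCCCCCl | starting material
7 | 4-chlorobutanal | O=CCCCCl | intermediate
8 | methyl propiolate | C#CC(=O)OC | starting material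
9 | methyl 3-(methylzincio)prop-2-ynoate (not isolated) | C[Zn]C#CC(=O)OC | intermediate
10 | methyl (S)-7-chloro-4-hydroxyhept-2-ynoate | COC(=O)C#C[C@@H](O)CCCCl | intermediate
11 | methyl (S,Z)-7-chloro-4-hydroxyhept-2-enoate (not isolated) | COC(=O)/C=C\[C@@H](O)CCCCl | intermediate
12 | (S)-5-(3-chloropropyl)furan-2(5H)-one | O=C1C=C[C@H](CCCCl)O1 | intermediate
13 | cis-fused cycloadduct (lactone C20 and O–C4 β, H5 and H10 α, 9β side chain) | O=C1O[C@@H](CCCCl)[C@@H]2CC=C(C)[C@H](CC/C(C)=C/COCc3ccc(OC)cc3)[C@H]12 | intermediate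
14 | potassium enolate of 13 (not isolated) | [K+].[O-]C1=C2[C@@H](CC/C(C)=C/COCc3ccc(OC)cc3)C(C)=CC[C@H]2[C@H](CCCCl)O1 | intermediate
15 | 15-[(4-methoxybenzyl)oxy]-18,19-dinorlabda-7,13E-dien-20,4β-olide | O=C3O[C@H]1CCC[C@@]32[C@@H](CC/C(C)=C/COCc4ccc(OC)cc4)C(C)=CC[C@@H]12 | intermediate
16 | 15-[(4-methoxybenzyl)oxy]-4β,20-epoxy-18,19-dinorlabda-7,13E-dien-20-ol (C20 epimers) | OC3O[C@H]1CCC[C@@]32[C@@H](CC/C(C)=C/COCc4ccc(OC)cc4)C(C)=CC[C@@H]12 | intermediate
17 | 4β-hydroxy-15-[(4-methoxybenzyl)oxy]-18,19-dinorlabda-7,13E-dien-20-al hydrazone (not isolated; C=N geometry not defined) | O[C@H]1CCC[C@]2(C=NN)[C@@H](CC/C(C)=C/COCc3ccc(OC)cc3)C(C)=CC[C@@H]12 | intermediate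
18 | 15-[(4-methoxybenzyl)oxy]-18,19-dinorlabda-7,13E-dien-4β-ol | O[C@H]1CCC[C@]2(C)[C@@H](CC/C(C)=C/COCc3ccc(OC)cc3)C(C)=CC[C@@H]12 | intermediate
19 | 15-[(4-methoxybenzyl)oxy]-18,19-dinorlabda-7,13E-dien-4-one | O=C1CCC[C@]2(C)[C@@H](CC/C(C)=C/COCc3ccc(OC)cc3)C(C)=CC[C@@H]12 | intermediate
20 | potassium 3-en-4-olate of 19 (not isolated) | [K+].[O-]C1=CCC[C@]2(C)[C@@H](CC/C(C)=C/COCc3ccc(OC)cc3)C(C)=CC[C@@H]12 | intermediate
21 | 15-[(4-methoxybenzyl)oxy]-18,19-dinorlabda-3,7,13E-trien-4-yl trifluoromethanesulfonate | O=S(=O)(OC1=CCC[C@]2(C)[C@@H](CC/C(C)=C/COCc3ccc(OC)cc3)C(C)=CC[C@@H]12)C(F)(F)F | intermediate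
22 | methyl 15-[(4-methoxybenzyl)oxy]-18-norlabda-3,7,13E-trien-19-oate | COC(=O)C1=CCC[C@]2(C)[C@@H](CC/C(C)=C/COCc3ccc(OC)cc3)C(C)=CC[C@@H]12 | intermediate
23 | lithium dienolate of 22 (not isolated) | [Li+].[O-]C(OC)=C1C=CC[C@]2(C)[C@@H](CC/C(C)=C/COCc3ccc(OC)cc3)C(C)=CC[C@@H]12 | intermediate
24 | methyl 15-[(4-methoxybenzyl)oxy]labda-2,7,13E-trien-19-oate | COC(=O)[C@@]1(C)C=CC[C@]2(C)[C@@H](CC/C(C)=C/COCc3ccc(OC)cc3)C(C)=CC[C@@H]12 | intermediate
25 | 15-[(4-methoxybenzyl)oxy]labda-2,7,13E-trien-19-ol | OC[C@@]1(C)C=CC[C@]2(C)[C@@H](CC/C(C)=C/COCc3ccc(OC)cc3)C(C)=CC[C@@H]12 | intermediate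
26 | 19-acetoxy-15-[(4-methoxybenzyl)oxy]labda-2,7,13E-triene | CC(=O)OC[C@@]1(C)C=CC[C@]2(C)[C@@H](CC/C(C)=C/COCc3ccc(OC)cc3)C(C)=CC[C@@H]12 | intermediate
27 | 2α-(disiamylboryl) derivative of 26 (not isolated) | CC(=O)OC[C@@]1(C)C[C@H](B(C(C)C(C)C)C(C)C(C)C)C[C@]2(C)[C@@H](CC/C(C)=C/COCc3ccc(OC)cc3)C(C)=CC[C@@H]12 | intermediate
28 | 19-acetoxy-15-[(4-methoxybenzyl)oxy]labda-7,13E-dien-2α-ol | CC(=O)OC[C@@]1(C)C[C@H](O)C[C@]2(C)[C@@H](CC/C(C)=C/COCc3ccc(OC)cc3)C(C)=CC[C@@H]12 | intermediate
29 | 19-acetoxylabda-7,13E-diene-2α,15-diol | CC(=O)OC[C@@]1(C)C[C@H](O)C[C@]2(C)[C@@H](CC/C(C)=C/CO)C(C)=CC[C@@H]12 | target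

Total step count: 18. Longest linear sequence: 15 steps (steps 1–3 and 7–18; the butenolide branch, steps 4–6 and 7–18, is equally long).

Steps most likely to fail

Step 7. The cycloaddition may be too slow at temperatures the diene tolerates, and regiocontrol may erode because the C9 alkyl and C8 methyl groups of the diene direct in opposite senses; the endo preference may also be weak. The fallback sets out from 2 and comes back at 15. Ozonolysis of the electron-rich 6,7-alkene (O3, pyridine, CH2Cl2, −78 °C; Me2S) gives aldehyde F1. A Wittig reaction with 3-(triphenylphosphoranylidene)butan-2-one gives (E)-enone F2, and TBSOTf/Et3N turns it into the 2-silyloxy diene F3, in which the enol ether makes C6 the unambiguous nucleophilic terminus and raises reactivity. Cycloaddition with 12 (toluene, 110 °C) gives silyl enol ether adduct F4, and the alkylation of step 8 gives tricyclic lactone F5. CsF/PhNTf2 converts it into enol triflate F6, which Pd(OAc)2/PPh3 with HCO2H and n-Bu3N reduces to 15.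

Step 14. Alkylation of the extended enolate may take place at the γ-carbon or from the β-face. The fallback sets out from 21 and comes back at 25. Reductive carbonylation (Pd(OAc)2, dppp, CO, Et3SiH, Et3N, DMF) gives enal F7. Its potassium dienolate (KOt-Bu, t-BuOH/THF) is α-methylated with MeI to the 4α-methyl β,γ-unsaturated aldehyde F8, and NaBH4 reduces this to 25.

Step 10. Ring opening of the bridged lactol to the hydrazone may be slow, so that the forcing basic conditions degrade the material before nitrogen is lost. The fallback sets out from 16 and comes back at 18. Condensation with TsNHNH2 (THF, 50 °C) gives the ring-opened tosylhydrazone F9, which is reduced with catecholborane (CHCl3, 0 °C) followed by NaOAc·3H2O (60 °C) to 18.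

Further compounds
F1 | step 7 | (E)-6-[(4-methoxybenzyl)oxy]-4-methylhex-4-enal | O=CCC/C(C)=C/COCc1ccc(OC)cc1
F2 | step 7 | (3E,7E)-9-[(4-methoxybenzyl)oxy]-3,7-dimethylnona-3,7-dien-2-one | CC(=O)/C(C)=C/CC/C(C)=C/COCc1ccc(OC)cc1
F3 | step 7 | tert-butyl({(3E,7E)-9-[(4-methoxybenzyl)oxy]-3,7-dimethylnona-1,3,7-trien-2-yl}oxy)dimethylsilane | C=C(O[Si](C)(C)C(C)(C)C)/C(C)=C/CC/C(C)=C/COCc1ccc(OC)cc1
F4 | step 7 | 7-silyloxy analogue of cycloadduct 13 | O=C1O[C@@H](CCCCl)[C@@H]2CC(O[Si](C)(C)C(C)(C)C)=C(C)[C@H](CC/C(C)=C/COCc3ccc(OC)cc3)[C@H]12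
F5 | step 7 | 7-silyloxy analogue of tricyclic lactone 15 | O=C3O[C@H]1CCC[C@@]32[C@@H](CC/C(C)=C/COCc4ccc(OC)cc4)C(C)=C(O[Si](C)(C)C(C)(C)C)C[C@@H]12
F6 | step 7 | 7-trifluoromethanesulfonyloxy analogue of tricyclic lactone 15 | O=C3O[C@H]1CCC[C@@]32[C@@H](CC/C(C)=C/COCc4ccc(OC)cc4)C(C)=C(OS(=O)(=O)C(F)(F)F)C[C@@H]12
F7 | step 14 | 15-[(4-methoxybenzyl)oxy]-18-norlabda-3,7,13E-trien-19-al | O=CC1=CCC[C@]2(C)[C@@H](CC/C(C)=C/COCc3ccc(OC)cc3)C(C)=CC[C@@H]12
F8 | step 14 | 15-[(4-methoxybenzyl)oxy]labda-2,7,13E-trien-19-al | O=C[C@@]1(C)C=CC[C@]2(C)[C@@H](CC/C(C)=C/COCc3ccc(OC)cc3)C(C)=CC[C@@H]12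
F9 | step 10 | 4β-hydroxy-15-[(4-methoxybenzyl)oxy]-18,19-dinorlabda-7,13E-dien-20-al tosylhydrazone | O[C@H]1CCC[C@]2(C=NNS(=O)(=O)c3ccc(C)cc3)[C@@H](CC/C(C)=C/COCc4ccc(OC)cc4)C(C)=CC[C@@H]12
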